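**Retrosynthetic overview**

- Numbering: C1 (quaternary C–CH3), C2/C3 (CH2), C4 (C(OH)iPr), C5 (fusion CH), C6 (CH–O), C7 (CH2), C8=C9 (C8 methylated), C10 (C=O). The strategy rests on the seven-membered ring: C5–C10, the C8 methyl and the oxygenated carbons C6 and C10 are the benzene ring of 3,5-dimethoxytoluene, and C1 is the single carbon inserted between C5 and C10.
- Key disconnection: C1–C5 and C1–C10 are broken and the aromatic C5–C10 bond restored, which leads back to the α-methyl α-diazoketone 14 tethered to the arene through C2–C3–C4 (Büchner reaction, read backwards).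
- 14 comes from β-silyloxy acid 12 and diazoethane. C4 is set by a phenol-directed enantioselective allylation of an aryl isopropyl ketone made from lithiated 3,5-dimethoxytoluene.
- After the key step the C2 ketone is removed through its enol triflate. The C6 enol ether is hydrolysed and transposed (Stork–Danheiser type) to the C6=C7/C10 dienone. β-Epoxidation and Pd–formate hydrogenolysis then place the C6 oxygen on the β face, so the arene oxygen at C6 only fixes the position and is not carried into the target. Acylation and desilylation finish the route.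
- Ring order: benzene ring first; cyclopentanone and cycloheptatriene together in the key step.

Key step: step 9

Remark 1: C1–C10 are the target numbers defined above, not IUPAC locants; α is the face of the C1 methyl group, β the opposite face.
Remark 2: the (S,S)-allylsilane 6 is assumed to deliver allyl to the ketone face that gives (R)-7. The sense must be confirmed on 7; if it is the reverse, the (R,R)-reagent is used and nothing else changes.

**Route**

Step 1
Reactants: 1 3,5-dimethoxytoluene; 2 N-methoxy-N-methylisobutyramide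
Product: 4 1-(2,6-dimethoxy-4-methylphenyl)-2-methylpropan-1-one, via aryllithium 3 (not isolated)
Conditions: n-BuLi, THF, 0 °C → rt; then 2, −78 → 0 °C; aq. NH4Cl
Reagents that add atoms: none
Why: Directed ortho-lithiation between the two methoxy groups followed by acylation with a Weinreb amide, whose chelated tetrahedral intermediate prevents over-addition.

Step 2
Reactants: 4 1-(2,6-dimethoxy-4-methylphenyl)-2-methylpropan-1-one
Product: 5 1-(2-hydroxy-6-methoxy-4-methylphenyl)-2-methylpropan-1-one
Conditions: BCl3 (1.1 equiv), CH2Cl2, −78 → 0 °C; H2O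
Reagents that add atoms: none
Why: Chelation-controlled demethylation: BCl3 bound between the ketone oxygen and an ortho methoxy group cleaves only that ether, and the symmetry of 4 makes the two ortho groups equivalent.

Step 3
Reactants: 5 1-(2-hydroxy-6-methoxy-4-methylphenyl)-2-methylpropan-1-one; 6 (S,S)-allyl(chloro)silane of N,N'-bis(4-bromobenzyl)cyclohexane-1,2-diamine
Product: 7 (R)-2-(3-hydroxy-2-methylhex-5-en-3-yl)-3-methoxy-5-methylphenol
Conditions: 6 (1.5 equiv), toluene, 40 °C; then MeOH, aq. NaHCO3
Reagents that add atoms: none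
Why: Phenol-directed ketone allylation with a strained chiral allylsilane (Leighton type): the phenol displaces chloride on silicon, the ketone binds the Lewis-acidic silicon and allyl is transferred intramolecularly, so the diamine and not the small size difference between aryl and isopropyl sets C4.

Step 4
Reactants: 7 (R)-2-(3-hydroxy-2-methylhex-5-en-3-yl)-3-methoxy-5-methylphenol
Product: 8 (R)-3-(2,6-dimethoxy-4-methylphenyl)-2-methylhex-5-en-3-ol
Conditions: MeI, K2CO3, acetone, rt
Reagents that add atoms: iodomethane, CI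
Why: Williamson ether synthesis; only the phenol is deprotonated by carbonate and the tertiary alcohol stays free.

Step 5
Reactants: 8 (R)-3-(2,6-dimethoxy-4-methylphenyl)-2-methylhex-5-en-3-ol
Product: 9 (R)-3-(2,6-dimethoxy-4-methylphenyl)-2-methyl-3-(triethylsilyloxy)hex-5-ene
Conditions: TESOTf, 2,6-lutidine, CH2Cl2, −78 → 0 °C
Reagents that add atoms: triethylsilyl trifluoromethanesulfonate, CC[Si](CC)(CC)OS(=O)(=O)C(F)(F)F
Why: Silylation with a silyl triflate and a hindered base is the standard protection of a crowded tertiary alcohol and keeps the medium free of acid that could ionise the benzylic carbinol.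

Step 6
Reactants: 9 (R)-3-(2,6-dimethoxy-4-methylphenyl)-2-methyl-3-(triethylsilyloxy)hex-5-ene
Product: 11 (R)-3-(2,6-dimethoxy-4-methylphenyl)-4-methyl-3-(triethylsilyloxy)pentanal, via diol 10 (not isolated)
Conditions: OsO4 (2 mol %), NaIO4, 2,6-lutidine, dioxane/H2O, rt
Reagents that add atoms: osmium tetroxide (catalytic), O=[Os](=O)(=O)=O; sodium periodate, [Na+].[O-]I(=O)(=O)=O
Why: Lemieux–Johnson oxidation: dihydroxylation of the only alkene and periodate cleavage of the diol, under conditions milder towards the electron-rich arene than ozone or RuO4.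

Step 7
Reactants: 11 (R)-3-(2,6-dimethoxy-4-methylphenyl)-4-methyl-3-(triethylsilyloxy)pentanal
Product: 12 (R)-3-(2,6-dimethoxy-4-methylphenyl)-4-methyl-3-(triethylsilyloxy)pentanoic acid
Conditions: NaClO2, NaH2PO4, 2-methyl-2-butene, t-BuOH/H2O, rt
Reagents that add atoms: sodium chlorite, [Na+].[O-]Cl=O
Why: Pinnick oxidation; the alkene scavenger removes HOCl so that the arene is not chlorinated, and the buffer spares the silyl ether.

Step 8
Reactants: 12 (R)-3-(2,6-dimethoxy-4-methylphenyl)-4-methyl-3-(triethylsilyloxy)pentanoic acid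
Product: 14 (R)-2-diazo-5-(2,6-dimethoxy-4-methylphenyl)-6-methyl-5-(triethylsilyloxy)heptan-3-one, via acid chloride 13 (not isolated)
Conditions: 1-chloro-N,N,2-trimethylpropenylamine (Ghosez), CH2Cl2, 0 °C → rt; then added to CH3CHN2 (3 equiv, ethereal, from N-ethyl-N-nitrosourea/KOH), −20 → 0 °C
Reagents that add atoms: diazoethane, CC=[N+]=[N-]
Why: Acylation of a diazoalkane by an acid chloride (Arndt–Eistert type): the acid chloride is formed under neutral conditions and a second equivalent of diazoethane takes up the HCl.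

Step 9
Reactants: 14 (R)-2-diazo-5-(2,6-dimethoxy-4-methylphenyl)-6-methyl-5-(triethylsilyloxy)heptan-3-one
Product: 16 (3R,8aS)-4,8-dimethoxy-6,8a-dimethyl-3-(propan-2-yl)-3-(triethylsilyloxy)-3,8a-dihydroazulen-1(2H)-one, via norcaradiene 15 (not isolated)
Conditions: Rh2(OAc)4 (1 mol %), CH2Cl2, 40 °C, slow addition of 14 (final 0.01 M)
Reagents that add atoms: none
Why: Rh(II) decomposes 14 to an electrophilic keto carbenoid at C1, which adds across the ipso–ortho bond of the arene (bonds C1–C5 and C1–C10) to give norcaradiene 15; disrotatory 6π electrocyclic opening then breaks the former aromatic bond C5–C10 and leaves cycloheptatriene 16 with both methoxy groups as enol ethers. The closest known reaction is the intramolecular Büchner reaction of 1-diazo-4-arylbutan-2-ones to 3,8a-dihydroazulen-1(2H)-ones, which is established for diazoethane-derived (α-methyl) diazoketones and for arenes bearing ortho substituents. The cyclopentanone closes by attack of C1 on the ipso carbon through the tether C2–C3–C4 (5-exo with respect to the C5–C10 π bond), and the seven-membered ring is not closed by cyclisation but arises by one-carbon expansion of the benzene ring. The one new stereocentre C1 is controlled by C4: allylic strain with the two ortho methoxy groups should hold the silyloxy oxygen in the arene plane, the tether carbon C3 on the face that is attacked and the isopropyl group on the opposite face, which places C1–CH3 cis to C4–O. The step needs arene addition to outrun the 1,2-hydride shift from the C1 methyl group, oxonium ylide formation at the silyl ether and C–H insertion into the isopropyl methine; the very electron-rich arene held next to the carbenoid, the crowded tertiary triethylsilyl ether, the deactivation of C–H bonds β to oxygen and the blocked ortho positions should secure this.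

Step 10
Reactants: 16 (3R,8aS)-4,8-dimethoxy-6,8a-dimethyl-3-(propan-2-yl)-3-(triethylsilyloxy)-3,8a-dihydroazulen-1(2H)-one
Product: 18 C2 enol triflate of 16 (C2(OTf)=C3), via lithium enolate 17 (not isolated)
Conditions: LiHMDS, THF, −78 °C; Comins' reagent, −78 → −40 °C; aq. NH4Cl
Reagents that add atoms: N-(5-chloropyridin-2-yl)bis(trifluoromethanesulfonyl)imide, FC(F)(F)S(=O)(=O)N(c1ccc(Cl)cn1)S(=O)(=O)C(F)(F)F
Why: Enolate O-triflation: C3 is the only enolisable position, the cold lithium enolate should not expel the C4 silyloxy group, and removing the C2 carbonyl takes away the acceptor that would let acid open the norcaradiene form.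

Step 11
Reactants: 18 C2 enol triflate of 16
Product: 19 C2=C3 alkene (4-isopropyl-6,10-dimethoxy-1,8-dimethyl-4-triethylsilyloxy-bicyclo[5.3.0]deca-2,5,7,9-tetraene in target numbering)
Conditions: Pd(OAc)2 (5 mol %), PPh3, HCO2H, n-Bu3N, DMF, 60 °C
Reagents that add atoms: none
Why: Palladium-catalysed formate reduction of an alkenyl triflate (Cacchi conditions): oxidative addition, decarboxylation of formate to Pd–H and reductive elimination, in a buffered medium that leaves the enol ethers intact.

Step 12
Reactants: 19 C2=C3 alkene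
Product: 20 bis(enol ether) triene with C2 and C3 as CH2 (4-isopropyl-6,10-dimethoxy-1,8-dimethyl-4-triethylsilyloxy-bicyclo[5.3.0]deca-5,7,9-triene)
Conditions: 2-nitrobenzenesulfonylhydrazide, Et3N, CH2Cl2, rt
Reagents that add atoms: none
Why: Diimide reduction: the reagent transfers H2 fastest to the strained cis-disubstituted cyclopentene C2=C3 and only slowly to the tri- and tetrasubstituted, electron-rich alkenes of the triene.

Step 13
Reactants: 20 bis(enol ether) triene
Product: 21 vinylogous ester (C6 ketone; C7=C8–C9=C10–OMe; C5–H β; trans ring fusion)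
Conditions: 0.05 M HCl, THF/H2O (4:1), 0 °C; NaHCO3
Reagents that add atoms: water, O
Why: Enol ether hydrolysis: C5 is the one carbon whose protonation gives a cation stabilised by both methoxy groups, water should add at the less hindered terminus C6 (next to C5–H, not to quaternary C1) and the resulting vinylogous ester resists further hydrolysis; the proton is expected to enter C5 from the β face, opposite C1–CH3 and C4–OSiEt3, which sets C5.

Step 14
Reactants: 21 vinylogous ester
Product: 23 dienone (C10 ketone; C8=C9 and C6=C7 alkenes; C5–H β), via allylic alcohol 22 (not isolated)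
Conditions: DIBAL-H, CH2Cl2, −78 °C; then 0.5 M HCl, THF, 0 °C
Reagents that add atoms: water, O
Why: Stork–Danheiser transposition in its dienyl form: 1,2-reduction of the vinylogous ester carbonyl, then acid-induced loss of the C6 hydroxyl through the methoxy-stabilised pentadienyl cation and hydrolysis at C10, with the acid mild enough to keep the tertiary silyl ether.

Step 15
Reactants: 23 dienone
Product: 24 6β,7β-epoxy enone
Conditions: mCPBA, NaHCO3, CH2Cl2, 0 °C
Reagents that add atoms: 3-chloroperbenzoic acid, OOC(=O)c1cccc(Cl)c1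
Why: Peracid epoxidation: the γ,δ-alkene of a linear dienone is the more electron-rich one, and the reagent should reach C6=C7 from the β face because the angular C1 methyl and the C4 silyloxy group cover the α face, which sets C6.

Step 16
Reactants: 24 6β,7β-epoxy enone
Product: 25 6β-hydroxy enone (C6–OH cis to C5–H; C7 = CH2; C8=C9–C10=O; 4-OTES)
Conditions: Pd2(dba)3·CHCl3 (2.5 mol %), n-Bu3P, HCO2H, Et3N, dioxane, rt
Reagents that add atoms: none
Why: Pd(0)-catalysed hydrogenolysis of an alkenyl oxirane with formate (Tsuji–Shimizu): the allylic C7–O bond ionises to a π-allyl complex and hydride is delivered to C7, which keeps the enone conjugated and leaves the C6–O bond and its configuration untouched.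

Step 17
Reactants: 25 6β-hydroxy enone; 26 3,4,5-trimethoxybenzoyl chloride
Product: 27 triethylsilyl ether of the target
Conditions: 26, Et3N, DMAP (cat.), CH2Cl2, 0 °C → rt
Reagents that add atoms: none
Why: DMAP-catalysed acylation of the only free hydroxyl group, a secondary equatorial alcohol.

Step 18
Reactants: 27 triethylsilyl ether of the target
Product: 28 CNP0218356.1
Conditions: HF·pyridine, pyridine, THF, 0 °C → rt
Reagents that add atoms: none
Why: Fluoride cleavage of the tertiary silyl ether under buffered, weakly acidic conditions, which avoid γ-deprotonation of the δ-acyloxy enone and loss of the ester.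

**Compound list**

1 | 3,5-dimethoxytoluene | COc1cc(C)cc(OC)c1 | starting material
2 | N-methoxy-N-methylisobutyramide | CC(C)C(=O)N(C)OC | starting material
3 | 2,6-dimethoxy-4-methylphenyllithium | [Li]c1c(OC)cc(C)cc1OC | intermediate
4 | 1-(2,6-dimethoxy-4-methylphenyl)-2-methylpropan-1-one | COc1cc(C)cc(OC)c1C(=O)C(C)C | intermediate
5 | 1-(2-hydroxy-6-methoxy-4-methylphenyl)-2-methylpropan-1-one | COc1cc(C)cc(O)c1C(=O)C(C)C | intermediate
6 | (3aS,7aS)-2-allyl-1,3-bis(4-bromobenzyl)-2-chlorooctahydro-1H-1,3,2-benzodiazasilole | C=CC[Si]1(Cl)N(Cc2ccc(Br)cc2)[C@H]2CCCC[C@@H]2N1Cc1ccc(Br)cc1 | starting material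
7 | (R)-2-(3-hydroxy-2-methylhex-5-en-3-yl)-3-methoxy-5-methylphenol | C=CC[C@@](O)(C(C)C)c1c(O)cc(C)cc1OC | intermediate
8 | (R)-3-(2,6-dimethoxy-4-methylphenyl)-2-methylhex-5-en-3-ol | C=CC[C@@](O)(C(C)C)c1c(OC)cc(C)cc1OC | intermediate
9 | (R)-3-(2,6-dimethoxy-4-methylphenyl)-2-methyl-3-(triethylsilyloxy)hex-5-ene | C=CC[C@@](O[Si](CC)(CC)CC)(C(C)C)c1c(OC)cc(C)cc1OC | intermediate
10 | (4R)-4-(2,6-dimethoxy-4-methylphenyl)-5-methyl-4-(triethylsilyloxy)hexane-1,2-diol, both C2 epimers | OCC(O)C[C@@](O[Si](CC)(CC)CC)(C(C)C)c1c(OC)cc(C)cc1OC | intermediate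
11 | (R)-3-(2,6-dimethoxy-4-methylphenyl)-4-methyl-3-(triethylsilyloxy)pentanal | O=CC[C@@](O[Si](CC)(CC)CC)(C(C)C)c1c(OC)cc(C)cc1OC | intermediate
12 | (R)-3-(2,6-dimethoxy-4-methylphenyl)-4-methyl-3-(triethylsilyloxy)pentanoic acid | OC(=O)C[C@@](O[Si](CC)(CC)CC)(C(C)C)c1c(OC)cc(C)cc1OC | intermediate
13 | (R)-3-(2,6-dimethoxy-4-methylphenyl)-4-methyl-3-(triethylsilyloxy)pentanoyl chloride | ClC(=O)C[C@@](O[Si](CC)(CC)CC)(C(C)C)c1c(OC)cc(C)cc1OC | intermediate
14 | (R)-2-diazo-5-(2,6-dimethoxy-4-methylphenyl)-6-methyl-5-(triethylsilyloxy)heptan-3-one | CC(=[N+]=[N-])C(=O)C[C@@](O[Si](CC)(CC)CC)(C(C)C)c1c(OC)cc(C)cc1OC | intermediate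
15 | norcaradiene valence isomer of 16 (cyclopropane C1–C5–C10; C6=C7 and C8=C9) | COC1=CC(C)=C[C@]2(OC)[C@@]3(C)C(=O)C[C@@](O[Si](CC)(CC)CC)(C(C)C)[C@@]123 | intermediate
16 | (3R,8aS)-4,8-dimethoxy-6,8a-dimethyl-3-(propan-2-yl)-3-(triethylsilyloxy)-3,8a-dihydroazulen-1(2H)-one; C1–CH3 cis to C4–O | COC1=CC(C)=CC(OC)=C2[C@](O[Si](CC)(CC)CC)(C(C)C)CC(=O)[C@]12C | intermediate
17 | lithium C2 enolate of 16 | COC1=CC(C)=CC(OC)=C2[C@](O[Si](CC)(CC)CC)(C(C)C)C=C(O[Li])[C@]12C | intermediate
18 | C2 enol triflate of 16 | COC1=CC(C)=CC(OC)=C2[C@](O[Si](CC)(CC)CC)(C(C)C)C=C(OS(=O)(=O)C(F)(F)F)[C@]12C | intermediate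
19 | C2=C3 alkene: 4-isopropyl-6,10-dimethoxy-1,8-dimethyl-4-triethylsilyloxy-bicyclo[5.3.0]deca-2,5,7,9-tetraene (target numbering) | COC1=CC(C)=CC(OC)=C2[C@](O[Si](CC)(CC)CC)(C(C)C)C=C[C@]12C | intermediate
20 | 4-isopropyl-6,10-dimethoxy-1,8-dimethyl-4-triethylsilyloxy-bicyclo[5.3.0]deca-5,7,9-triene (target numbering) | COC1=CC(C)=CC(OC)=C2[C@](O[Si](CC)(CC)CC)(C(C)C)CC[C@]12C | intermediate
21 | vinylogous ester: 10-methoxy-7,9-dien-6-one, 4-OTES, C5–H β (trans-fused) | COC1=CC(C)=CC(=O)[C@H]2[C@](O[Si](CC)(CC)CC)(C(C)C)CC[C@]12C | intermediate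
22 | allylic alcohol: 10-methoxy-7,9-dien-6-ol, 4-OTES (C6 epimers) | COC1=CC(C)=CC(O)[C@H]2[C@](O[Si](CC)(CC)CC)(C(C)C)CC[C@]12C | intermediate
23 | dienone: 6,8-dien-10-one, 4-OTES, C5–H β | O=C1C=C(C)C=C[C@H]2[C@](O[Si](CC)(CC)CC)(C(C)C)CC[C@]12C | intermediate
24 | 6β,7β-epoxy-8-en-10-one, 4-OTES | O=C1C=C(C)[C@@H]3O[C@@H]3[C@H]2[C@](O[Si](CC)(CC)CC)(C(C)C)CC[C@]12C | intermediate
25 | 6β-hydroxy-8-en-10-one, 4-OTES (C6–OH cis to C5–H) | O[C@H]1CC(C)=CC(=O)[C@@]2(C)CC[C@@](O[Si](CC)(CC)CC)(C(C)C)[C@H]12 | intermediate
26 | 3,4,5-trimethoxybenzoyl chloride | COc1cc(C(Cl)=O)cc(OC)c1OC | starting material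
27 | triethylsilyl ether of the target | COc1cc(C(=O)O[C@H]2CC(C)=CC(=O)[C@@]3(C)CC[C@@](O[Si](CC)(CC)CC)(C(C)C)[C@H]23)cc(OC)c1OC | intermediate
28 | CNP0218356.1: (1S,4R,5S,6S)-4-hydroxy-4-isopropyl-1,8-dimethyl-10-oxobicyclo[5.3.0]dec-8-en-6-yl 3,4,5-trimethoxybenzoate (target numbering) | COc1cc(C(=O)O[C@H]2CC(C)=CC(=O)[C@@]3(C)CC[C@@](O)(C(C)C)[C@H]23)cc(OC)c1OC | target

**Step count**

Total: 18 steps. Longest linear sequence: 18 steps (1 → 28).

**Steps most likely to fail**

Step 9. The carbenoid may be diverted before it reaches the arene: by a 1,2-hydride shift from the C1 methyl group, or by capture at the C4 silyl ether oxygen with silyl transfer. It may also add through the rotamer that holds the isopropyl group in the arene plane, which erodes facial selectivity at C1. The fallback sets out from acid 12 and returns at 16. The acid chloride 13 is condensed with lithiated methyl phenyl sulfone (2 equiv, THF, −78 °C) to give β-keto sulfone F1. Diazo transfer (4-acetamidobenzenesulfonyl azide, Et3N, MeCN) gives α-diazo-β-keto sulfone F2, an acceptor/acceptor carbenoid precursor that has no hydrogen for a 1,2-shift and forms a more selective carbenoid. Rh(II)- or Cu(hfacac)2-catalysed arene addition then gives the C1-sulfonyl cycloheptatriene F3. Reductive desulfonylation (SmI2, THF/HMPA, −78 °C) generates the C1 enolate regiospecifically, and methyl iodide is expected to alkylate it on the face away from the isopropyl group, giving 16.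

Step 13. Water may capture the pentadienyl cation at C10 instead of C6 (poor site selectivity), the proton may enter C5 from the α face, or the C4 silyl ether may ionise before C-protonation. The fallback sets out from 20 and returns at 23. Both enol ethers are hydrolysed (0.5 M HCl, THF, 0 °C → rt) to the ene-1,5-dione F4. This is reached whichever terminus water attacks first, and C5, now α to the C6 ketone, is set under thermodynamic control with the C5–C6 bond trans to the isopropyl group. NaBH4 (MeOH/CH2Cl2, −78 °C) reduces the non-conjugated C6 ketone in preference to the hindered enone and gives hydroxy enone F5, whose C6 configuration does not matter. Mesylation (MsCl, Et3N) gives mesylate F6, and DBU removes a C7 proton and expels the mesylate to give dienone 23.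

Step 12. Diimide may lose chemoselectivity: it may also reduce the triene, or react too slowly at the C2=C3 bond flanked by two quaternary carbons. The fallback sets out from 16 and returns at 23, removing the C2 oxygen by a radical only after C1 no longer carries alkenyl groups that would allow a fast 1,2-vinyl shift. NaBH4 (MeOH, 0 °C) gives C2 alcohol F7. Mild acid hydrolysis as in step 13 gives hydroxy vinylogous ester F8. DIBAL-H followed by dilute acid as in step 14 gives hydroxy dienone F9. Phenyl chlorothionoformate (pyridine, DMAP) gives thionocarbonate F10. Barton–McCombie reduction (Bu3SnH at high concentration, AIBN, toluene, 80 °C) then gives 23; the high hydride concentration is meant to outrun a 1,2-acyl shift of the C2 radical.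

**Further compounds**

F1 | step 9 | (R)-4-(2,6-dimethoxy-4-methylphenyl)-5-methyl-1-(phenylsulfonyl)-4-(triethylsilyloxy)hexan-2-one | O=C(CS(=O)(=O)c1ccccc1)C[C@@](O[Si](CC)(CC)CC)(C(C)C)c1c(OC)cc(C)cc1OC
F2 | step 9 | (R)-1-diazo-4-(2,6-dimethoxy-4-methylphenyl)-5-methyl-1-(phenylsulfonyl)-4-(triethylsilyloxy)hexan-2-one | [N-]=[N+]=C(C(=O)C[C@@](O[Si](CC)(CC)CC)(C(C)C)c1c(OC)cc(C)cc1OC)S(=O)(=O)c1ccccc1
F3 | step 9 | analogue of 16 with phenylsulfonyl in place of the C1 methyl group | COC1=CC(C)=CC(OC)=C2[C@](O[Si](CC)(CC)CC)(C(C)C)CC(=O)C12S(=O)(=O)c1ccccc1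
F4 | step 13 | ene-1,5-dione: 8-ene-6,10-dione, 4-OTES, C5–H β | O=C1CC(C)=CC(=O)[C@@]2(C)CC[C@@](O[Si](CC)(CC)CC)(C(C)C)[C@H]12
F5 | step 13 | 6-hydroxy-8-en-10-one, 4-OTES (C6 epimers) | OC1CC(C)=CC(=O)[C@@]2(C)CC[C@@](O[Si](CC)(CC)CC)(C(C)C)[C@H]12
F6 | step 13 | C6 methanesulfonate of F5 | CS(=O)(=O)OC1CC(C)=CC(=O)[C@@]2(C)CC[C@@](O[Si](CC)(CC)CC)(C(C)C)[C@H]12
F7 | step 12 | C2 alcohol of 16 (C2 epimers) | COC1=CC(C)=CC(OC)=C2[C@](O[Si](CC)(CC)CC)(C(C)C)CC(O)[C@]12C
F8 | step 12 | 2-hydroxy analogue of 21 | COC1=CC(C)=CC(=O)[C@H]2[C@](O[Si](CC)(CC)CC)(C(C)C)CC(O)[C@]12C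
F9 | step 12 | 2-hydroxy analogue of 23 | O=C1C=C(C)C=C[C@H]2[C@](O[Si](CC)(CC)CC)(C(C)C)CC(O)[C@]12C
F10 | step 12 | O-phenyl thionocarbonate of F9 | O=C1C=C(C)C=C[C@H]2[C@](O[Si](CC)(CC)CC)(C(C)C)CC(OC(=S)Oc3ccccc3)[C@]12C
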